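**Retrosynthetic overview** (cembrane numbering: C1 = lactone CH bearing C15, C2 = ring CH2, C18 = CH2OH on C4)
1. The target ⇐ its 3,18-O-silylene derivative ⇐ 14-membered ring closure at C1–C2, the bond formed when geranylgeranyl diphosphate cyclises to the cembrane ring.
2. That closure: a C2 radical attacks C1 of the C1=C15 alkene and the C15 radical sheds a C17 substituent (PhSO2•), as the C15 cation sheds H+ in Nature; this gives the exo-methylene lactone and the 1,14-trans fusion in one step.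
3. Cyclisation precursor ⇐ vinylogous Mukaiyama aldol (C13–C14, sets 13S/14R) of a C2–C13 enal with a 3-(sulfonylmethyl)-2-silyloxyfuran made from tulipalin A.
4. Enal ⇐ (E)-β-farnesene: allylic oxidation (C13), Z-selective 1,4-diboration/oxidation (O at C2, C18), Sharpless epoxidation, Payne rearrangement–selenolate opening (3,4-diol by epoxide opening; C2–SePh as radical precursor).
5. Ring order: the five-membered lactone ring is carried in from the furanone; the 14-membered carbocycle is formed once, in step 12.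

Assumption: the SMILES is read as the (1R,3S,4S,13S,14R,7E,11E) isomer; the sense of induction quoted for the aldol catalyst (step 11) is taken from its usual behaviour and should be confirmed on the first adduct.

**Step 1**
Reactants: 1 (E)-β-farnesene
Product: 3 (2E,6E)-2,6-dimethyl-10-methylidenedodeca-2,6,11-trienal, via allylic alcohol 2 (not isolated)
Conditions: SeO2 (0.3 equiv), tBuOOH (3 equiv), salicylic acid (0.1 equiv), CH2Cl2, 0 °C → rt; then MnO2, CH2Cl2, rt
Reagents that add atoms: tert-butyl hydroperoxide, CC(C)(C)OO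
Why: Riley allylic oxidation (ene then [2,3] shift) attacks the (E)-methyl of the terminal trisubstituted alkene, the most electron-rich ene partner, and MnO2 converges the alcohol/aldehyde mixture to the (E)-enal; no stereocentre is formed.

**Step 2**
Reactants: 3 (2E,6E)-2,6-dimethyl-10-methylidenedodeca-2,6,11-trienal
Product: 4 (2E,6E)-1,1-dimethoxy-2,6-dimethyl-10-methylidenedodeca-2,6,11-triene
Conditions: HC(OMe)3, MeOH, pyridinium p-toluenesulfonate (5 mol %), 0 °C → rt
Reagents that add atoms: trimethyl orthoformate, COC(OC)OC; methanol, CO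
Why: acid-catalysed acetalisation masks the enal against the peroxide, hydroxide and selenolate used in steps 3–6.

**Step 3**
Reactants: 4 (2E,6E)-1,1-dimethoxy-2,6-dimethyl-10-methylidenedodeca-2,6,11-triene
Product: 6 (2Z)-2-[(3E,7E)-9,9-dimethoxy-4,8-dimethylnona-3,7-dien-1-yl]but-2-ene-1,4-diol, via bis(boronate) 5 (not isolated)
Conditions: bis(pinacolato)diboron (1.05 equiv), Pt(PPh3)4 (3 mol %), toluene, 80 °C; then NaOH, H2O2, THF–H2O, 0 °C
Reagents that add atoms: bis(pinacolato)diboron, CC1(C)OB(OC1(C)C)B1OC(C)(C)C(C)(C)O1 (boryl groups of 5); hydrogen peroxide, OO (both O atoms of 6)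
Why: zerovalent platinum adds B–B 1,4 across the s-cis diene only (1,4-diboration of 1,3-dienes), giving the cis-1,4-bis(allylboronate), and stereoretentive oxidation gives the (Z)-diol in which C2 and C5 are trans across C3=C4.

**Step 4**
Reactants: 6 (2Z)-2-[(3E,7E)-9,9-dimethoxy-4,8-dimethylnona-3,7-dien-1-yl]but-2-ene-1,4-diol
Product: 7 (2Z,6E,10E)-3-(hydroxymethyl)-12,12-dimethoxy-7,11-dimethyldodeca-2,6,10-trien-1-yl acetate
Conditions: AcCl (1.0 equiv), 2,4,6-collidine, CH2Cl2, −78 °C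
Reagents that add atoms: acetyl chloride, CC(Cl)=O
Why: sterically controlled mono-acylation takes the C2–OH on the vinylic CH in preference to the C18–OH beside the fully substituted alkene carbon; the regioisomer and diacetate are removed by chromatography and diol is recycled.

**Step 5**
Reactants: 7 (2Z,6E,10E)-3-(hydroxymethyl)-12,12-dimethoxy-7,11-dimethyldodeca-2,6,10-trien-1-yl acetate
Product: 8 [(2R,3S)-3-[(3E,7E)-9,9-dimethoxy-4,8-dimethylnona-3,7-dien-1-yl]-3-(hydroxymethyl)oxiran-2-yl]methyl acetate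
Conditions: Ti(OiPr)4 (0.3 equiv), diisopropyl L-(+)-tartrate (0.36 equiv), tBuOOH (2 equiv), 4 Å MS, CH2Cl2, −20 °C
Reagents that add atoms: tert-butyl hydroperoxide, CC(C)(C)OO
Why: Sharpless asymmetric epoxidation directed by the free C18–OH touches only the C3=C4 alkene, and L-(+)-tartrate delivers oxygen to the face that gives the (3R,4S) epoxide (cembrane numbering).

**Step 6**
Reactants: 8 [(2R,3S)-3-[(3E,7E)-9,9-dimethoxy-4,8-dimethylnona-3,7-dien-1-yl]-3-(hydroxymethyl)oxiran-2-yl]methyl acetate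
Product: 11 (2S,3R)-2-[(3E,7E)-9,9-dimethoxy-4,8-dimethylnona-3,7-dien-1-yl]-4-(phenylselanyl)butane-1,2,3-triol, via epoxy diol 9 (not isolated), via terminal epoxide 10 (not isolated)
Conditions: (PhSe)2 (0.6 equiv), NaBH4, EtOH, rt; then 8, 1 M aq NaOH, tBuOH, 65 °C
Reagents that add atoms: diphenyl diselenide, c1ccccc1[Se][Se]c1ccccc1
Why: Payne rearrangement–opening: hydroxide removes the acetate, the C2 alkoxide attacks C3 with inversion (SN2 at the secondary carbon, preferred over attack of the C18 alkoxide at quaternary C4), and selenolate opens the resulting terminal epoxide at C2, so C3 is inverted and C4 retained, which is the target's 3S,4S arrangement.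

**Step 7**
Reactants: 11 (2S,3R)-2-[(3E,7E)-9,9-dimethoxy-4,8-dimethylnona-3,7-dien-1-yl]-4-(phenylselanyl)butane-1,2,3-triol
Product: 13 (2E,6E)-9-[(4R,5S)-2,2-di-tert-butyl-5-hydroxy-4-[(phenylselanyl)methyl]-1,3,2-dioxasilinan-5-yl]-2,6-dimethylnona-2,6-dienal, via silylene acetal 12 (not isolated)
Conditions: tBu2Si(OTf)2 (1.1 equiv), 2,6-lutidine, CH2Cl2, 0 °C; then pyridinium p-toluenesulfonate, acetone–H2O, rt
Reagents that add atoms: di-tert-butylsilyl bis(trifluoromethanesulfonate), CC(C)(C)[Si](OS(=O)(=O)C(F)(F)F)(OS(=O)(=O)C(F)(F)F)C(C)(C)C; water, O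
Why: the silylene bridges the primary C18–OH and secondary C3–OH as a six-membered dioxasilinane (the five-membered ring through tertiary O4 is disfavoured), and the allylic dimethyl acetal is then hydrolysed under conditions that spare silylene, selenide and alkenes.

**Step 8**
Reactants: 14 tulipalin A (3-methylideneoxolan-2-one)
Product: 16 3-(bromomethyl)furan-2(5H)-one, via dibromide 15 (not isolated)
Conditions: Br2, CH2Cl2, 0 °C; then Et3N, 0 °C → rt
Reagents that add atoms: bromine, BrBr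
Why: bromine addition followed by E2 loss of HBr (tertiary bromide and ring CH2) gives the conjugated endocyclic butenolide that keeps the allylic bromide.

**Step 9**
Reactants: 16 3-(bromomethyl)furan-2(5H)-one
Product: 17 3-[(phenylsulfonyl)methyl]furan-2(5H)-one
Conditions: PhSO2Na, DMF, rt
Reagents that add atoms: sodium benzenesulfinate, [Na+].[O-]S(=O)c1ccccc1
Why: S-alkylation of the sulfinate by the allylic bromide (SN2, or SN2′ followed by isomerisation) converges on the conjugated allyl sulfone.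

**Step 10**
Reactants: 17 3-[(phenylsulfonyl)methyl]furan-2(5H)-one
Product: 18 tert-butyl(dimethyl)({3-[(phenylsulfonyl)methyl]furan-2-yl}oxy)silane
Conditions: tBuMe2SiOTf, Et3N, CH2Cl2, 0 °C
Reagents that add atoms: tert-butyldimethylsilyl trifluoromethanesulfonate, CC(C)(C)[Si](C)(C)OS(=O)(=O)C(F)(F)F
Why: soft enolisation at C5 of the butenolide gives the aromatic 2-silyloxyfuran, a vinylogous silyl ketene acetal.

**Step 11**
Reactants: 13 (2E,6E)-9-[(4R,5S)-2,2-di-tert-butyl-5-hydroxy-4-[(phenylselanyl)methyl]-1,3,2-dioxasilinan-5-yl]-2,6-dimethylnona-2,6-dienal; 18 tert-butyl(dimethyl)({3-[(phenylsulfonyl)methyl]furan-2-yl}oxy)silane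
Product: 19 (5R)-5-[(1S,2E,6E)-9-[(4R,5S)-2,2-di-tert-butyl-5-hydroxy-4-[(phenylselanyl)methyl]-1,3,2-dioxasilinan-5-yl]-1-hydroxy-2,6-dimethylnona-2,6-dien-1-yl]-3-[(phenylsulfonyl)methyl]furan-2(5H)-one
Conditions: SiCl4 (1.5 equiv), (R,R)-N,N′-bis[4,5-dihydro-3,5-dimethyl-4-(3H-dinaphtho[2,1-d:1′,2′-f][1,3,2]diazaphosphepin-4-yl 4-oxide)]-N,N′-dimethylpentane-1,5-diamine (5 mol %), iPr2NEt (0.2 equiv), CH2Cl2, −78 °C; then aq NaHCO3
Reagents that add atoms: none
Why: vinylogous Mukaiyama aldol in which the chiral phosphoramide-bound SiCl3+ activates the enal and the furan attacks through C5 in an open transition state, giving the anti (erythro) adduct by Re-face attack on the aldehyde, i.e. 13S and 14R; the tertiary OH is only transiently silylated and is freed on work-up.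

**Step 12**
Reactants: 19 (5R)-5-[(1S,2E,6E)-9-[(4R,5S)-2,2-di-tert-butyl-5-hydroxy-4-[(phenylselanyl)methyl]-1,3,2-dioxasilinan-5-yl]-1-hydroxy-2,6-dimethylnona-2,6-dien-1-yl]-3-[(phenylsulfonyl)methyl]furan-2(5H)-one
Product: 20 3,18-O-(di-tert-butylsilanediyl) derivative of the target
Conditions: (Bu3Sn)2 (2 equiv), MgBr2·OEt2 (5 equiv), hν (300 nm), CH2Cl2, −78 °C, 1 mM
Reagents that add atoms: none
Why: Proposed new method: Bu3Sn• abstracts PhSe from C2, the primary radical closes the 14-membered ring by adding to C1 of the MgBr2-activated butenolide on the face anti to the C14 side chain (sets 1R, trans fusion), and the C15 radical expels PhSO2• by β-scission to give the exo-methylene lactone; the low temperature and Lewis acid are chosen because the competing 6-exo closure onto C7=C8 and the 1,5-H shift from C6 have higher barriers than Lewis-acid-assisted conjugate addition; closest known reactions are radical allylation with 2-(sulfonylmethyl)acrylates, 14-membered radical macrocyclisation onto enoates and Lewis-acid-promoted radical conjugate addition at −78 °C.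

**Step 13**
Reactants: 20 3,18-O-(di-tert-butylsilanediyl) derivative of the target
Product: 21 target
Conditions: HF·pyridine, pyridine, THF, 0 °C → rt
Reagents that add atoms: none
Why: fluoride cleaves the silylene without touching the α-methylene lactone, the allylic alcohol or the alkenes; no stereocentre is affected.

**Compound list**
1 | (E)-β-farnesene | C=CC(=C)CC/C=C(\C)CCC=C(C)C | starting material
2 | (2E,6E)-2,6-dimethyl-10-methylidenedodeca-2,6,11-trien-1-ol | C=CC(=C)CC/C=C(\C)CC/C=C(\C)CO | intermediate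
3 | (2E,6E)-2,6-dimethyl-10-methylidenedodeca-2,6,11-trienal | C=CC(=C)CC/C=C(\C)CC/C=C(\C)C=O | intermediate
4 | (2E,6E)-1,1-dimethoxy-2,6-dimethyl-10-methylidenedodeca-2,6,11-triene | C=CC(=C)CC/C=C(\C)CC/C=C(\C)C(OC)OC | intermediate
5 | 2,2′-[(2E)-2-[(3E,7E)-9,9-dimethoxy-4,8-dimethylnona-3,7-dien-1-yl]but-2-ene-1,4-diyl]bis(4,4,5,5-tetramethyl-1,3,2-dioxaborolane) (boryl groups cis) | CC1(C)OB(C/C=C(\CB2OC(C)(C)C(C)(C)O2)CC/C=C(\C)CC/C=C(\C)C(OC)OC)OC1(C)C | intermediate
6 | (2Z)-2-[(3E,7E)-9,9-dimethoxy-4,8-dimethylnona-3,7-dien-1-yl]but-2-ene-1,4-diol | OC/C=C(\CO)CC/C=C(\C)CC/C=C(\C)C(OC)OC | intermediate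
7 | (2Z,6E,10E)-3-(hydroxymethyl)-12,12-dimethoxy-7,11-dimethyldodeca-2,6,10-trien-1-yl acetate | CC(=O)OC/C=C(\CO)CC/C=C(\C)CC/C=C(\C)C(OC)OC | intermediate
8 | [(2R,3S)-3-[(3E,7E)-9,9-dimethoxy-4,8-dimethylnona-3,7-dien-1-yl]-3-(hydroxymethyl)oxiran-2-yl]methyl acetate | CC(=O)OC[C@H]1O[C@]1(CO)CC/C=C(\C)CC/C=C(\C)C(OC)OC | intermediate
9 | [(2S,3R)-2-[(3E,7E)-9,9-dimethoxy-4,8-dimethylnona-3,7-dien-1-yl]oxirane-2,3-diyl]dimethanol | OC[C@H]1O[C@]1(CO)CC/C=C(\C)CC/C=C(\C)C(OC)OC | intermediate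
10 | (2S,5E,9E)-11,11-dimethoxy-6,10-dimethyl-2-[(2S)-oxiran-2-yl]undeca-5,9-diene-1,2-diol | C1O[C@@H]1[C@@](O)(CO)CC/C=C(\C)CC/C=C(\C)C(OC)OC | intermediate
11 | (2S,3R)-2-[(3E,7E)-9,9-dimethoxy-4,8-dimethylnona-3,7-dien-1-yl]-4-(phenylselanyl)butane-1,2,3-triol | c1ccccc1[Se]C[C@H](O)[C@@](O)(CO)CC/C=C(\C)CC/C=C(\C)C(OC)OC | intermediate
12 | (4R,5S)-2,2-di-tert-butyl-5-[(3E,7E)-9,9-dimethoxy-4,8-dimethylnona-3,7-dien-1-yl]-4-[(phenylselanyl)methyl]-1,3,2-dioxasilinan-5-ol | c1ccccc1[Se]C[C@@H]2O[Si](C(C)(C)C)(C(C)(C)C)OC[C@@]2(O)CC/C=C(\C)CC/C=C(\C)C(OC)OC | intermediate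
13 | (2E,6E)-9-[(4R,5S)-2,2-di-tert-butyl-5-hydroxy-4-[(phenylselanyl)methyl]-1,3,2-dioxasilinan-5-yl]-2,6-dimethylnona-2,6-dienal | c1ccccc1[Se]C[C@@H]2O[Si](C(C)(C)C)(C(C)(C)C)OC[C@@]2(O)CC/C=C(\C)CC/C=C(\C)C=O | intermediate
14 | tulipalin A (3-methylideneoxolan-2-one) | C=C1CCOC1=O | starting material
15 | 3-bromo-3-(bromomethyl)oxolan-2-one (racemic) | BrCC1(Br)CCOC1=O | intermediate
16 | 3-(bromomethyl)furan-2(5H)-one | BrCC1=CCOC1=O | intermediate
17 | 3-[(phenylsulfonyl)methyl]furan-2(5H)-one | O=C1OCC=C1CS(=O)(=O)c1ccccc1 | intermediate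
18 | tert-butyl(dimethyl)({3-[(phenylsulfonyl)methyl]furan-2-yl}oxy)silane | CC(C)(C)[Si](C)(C)Oc1occc1CS(=O)(=O)c1ccccc1 | intermediate
19 | (5R)-5-[(1S,2E,6E)-9-[(4R,5S)-2,2-di-tert-butyl-5-hydroxy-4-[(phenylselanyl)methyl]-1,3,2-dioxasilinan-5-yl]-1-hydroxy-2,6-dimethylnona-2,6-dien-1-yl]-3-[(phenylsulfonyl)methyl]furan-2(5H)-one | c1ccccc1[Se]C[C@@H]2O[Si](C(C)(C)C)(C(C)(C)C)OC[C@@]2(O)CC/C=C(\C)CC/C=C(\C)[C@H](O)[C@@H]1OC(=O)C(CS(=O)(=O)c3ccccc3)=C1 | intermediate
20 | 3,18-O-(di-tert-butylsilanediyl) derivative of the target | C=C1C(=O)O[C@@H]2[C@@H]1C[C@@H]3O[Si](C(C)(C)C)(C(C)(C)C)OC[C@@]3(O)CC/C=C(\C)CC/C=C(\C)[C@@H]2O | intermediate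
21 | (1R,3S,4S,7E,11E,13S,14R)-3,4,13,18-tetrahydroxycembra-7,11,15(17)-trien-16,14-olide | C=C1C(=O)O[C@@H]2[C@@H]1C[C@H](O)[C@@](O)(CO)CC/C=C(\C)CC/C=C(\C)[C@@H]2O | target

**Total step count:** 13. **Longest linear sequence:** 10 steps (1–7, 11–13, from (E)-β-farnesene).

**Three steps most likely to fail**

Step 12 (radical macrocyclisation). The C2 radical can instead close a six-membered ring onto C7=C8 or take an allylic hydrogen from C6. Stannyl radicals may also attack the allyl sulfone, and the cis-fused lactone may form alongside the trans. The fallback sets out from 13 and comes back at 20; it separates ring closure from methylene formation and uses the less hindered parent butenolide. Aldehyde 13 is combined under the step 11 conditions with commercial 2-(trimethylsilyloxy)furan to give the 3-unsubstituted butenolide adduct F1. Reductive Giese closure ((Me3Si)3SiH by syringe pump, Et3B/O2, MgBr2·OEt2, CH2Cl2, −78 °C) gives the saturated trans-fused lactone F2. Enolisation (LiN(iPr)2, 3.3 equiv, THF, −78 °C) and Me2N=CH2+ I− give the Mannich base F3, which with MeI and then NaHCO3 eliminates to 20.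

Step 11 (vinylogous aldol). The sulfonylmethyl-substituted furan and the α-branched enal may react with poor anti selectivity or with the opposite relative configuration. The fallback sets out from 13 and 18 and comes back at 19; it corrects C13 after the aldol instead of relying on the anti mode. If the aldol proves syn-selective, the (S,S)-catalyst is used so that C14 is still R, giving the (13R,14R) syn adduct F4. Mitsunobu inversion (4-nitrobenzoic acid, PPh3, diisopropyl azodicarboxylate, toluene, 0 °C) gives the (13S) 4-nitrobenzoate F5. Mild methanolysis (Mg(OMe)2, MeOH, 0 °C) then returns 19.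

Step 6 (Payne rearrangement–selenolate opening). Selenolate may attack the 3,4-epoxide directly, or the rearrangement may run through the C18 arm and put selenium on C18. The fallback sets out from 8 and comes back at 11; it blocks the competing arm and runs the events stepwise. Silylation of 8 (tBuMe2SiCl, imidazole, DMF) gives the C18 silyl ether of the epoxy acetate F6. K2CO3/MeOH removes the acetate so that only the C2 alkoxide can rearrange, and PhSeNa (from (PhSe)2/NaBH4, EtOH, 50 °C) opens the terminal epoxide to the C18 silyl ether of the selenide diol F7. Bu4NF in THF then gives 11.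

**Further compounds**
F1 | step 12 | (5R)-5-[(1S,2E,6E)-9-[(4R,5S)-2,2-di-tert-butyl-5-hydroxy-4-[(phenylselanyl)methyl]-1,3,2-dioxasilinan-5-yl]-1-hydroxy-2,6-dimethylnona-2,6-dien-1-yl]furan-2(5H)-one | c1ccccc1[Se]C[C@@H]2O[Si](C(C)(C)C)(C(C)(C)C)OC[C@@]2(O)CC/C=C(\C)CC/C=C(\C)[C@H](O)[C@@H]1OC(=O)C=C1
F2 | step 12 | 3,18-O-(di-tert-butylsilanediyl)-17-nor derivative of the target (saturated lactone, C15 = CH2) | C1C(=O)O[C@@H]2[C@@H]1C[C@@H]3O[Si](C(C)(C)C)(C(C)(C)C)OC[C@@]3(O)CC/C=C(\C)CC/C=C(\C)[C@@H]2O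
F3 | step 12 | 15-[(dimethylamino)methyl] derivative of F2 (Mannich base, C15 epimers) | CN(C)CC1C(=O)O[C@@H]2[C@@H]1C[C@@H]3O[Si](C(C)(C)C)(C(C)(C)C)OC[C@@]3(O)CC/C=C(\C)CC/C=C(\C)[C@@H]2O
F4 | step 11 | (5R)-5-[(1R,2E,6E)-9-[(4R,5S)-2,2-di-tert-butyl-5-hydroxy-4-[(phenylselanyl)methyl]-1,3,2-dioxasilinan-5-yl]-1-hydroxy-2,6-dimethylnona-2,6-dien-1-yl]-3-[(phenylsulfonyl)methyl]furan-2(5H)-one | c1ccccc1[Se]C[C@@H]2O[Si](C(C)(C)C)(C(C)(C)C)OC[C@@]2(O)CC/C=C(\C)CC/C=C(\C)[C@@H](O)[C@@H]1OC(=O)C(CS(=O)(=O)c3ccccc3)=C1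
F5 | step 11 | (1S,2E,6E)-9-[(4R,5S)-2,2-di-tert-butyl-5-hydroxy-4-[(phenylselanyl)methyl]-1,3,2-dioxasilinan-5-yl]-2,6-dimethyl-1-[(2R)-5-oxo-4-[(phenylsulfonyl)methyl]-2,5-dihydrofuran-2-yl]nona-2,6-dien-1-yl 4-nitrobenzoate | c1ccccc1[Se]C[C@@H]2O[Si](C(C)(C)C)(C(C)(C)C)OC[C@@]2(O)CC/C=C(\C)CC/C=C(\C)[C@H](OC(=O)c4ccc(cc4)[N+](=O)[O-])[C@@H]1OC(=O)C(CS(=O)(=O)c3ccccc3)=C1
F6 | step 6 | [(2R,3S)-3-({[tert-butyl(dimethyl)silyl]oxy}methyl)-3-[(3E,7E)-9,9-dimethoxy-4,8-dimethylnona-3,7-dien-1-yl]oxiran-2-yl]methyl acetate | CC(=O)OC[C@H]1O[C@]1(CO[Si](C)(C)C(C)(C)C)CC/C=C(\C)CC/C=C(\C)C(OC)OC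
F7 | step 6 | (2S,3R)-1-{[tert-butyl(dimethyl)silyl]oxy}-2-[(3E,7E)-9,9-dimethoxy-4,8-dimethylnona-3,7-dien-1-yl]-4-(phenylselanyl)butane-2,3-diol | c1ccccc1[Se]C[C@H](O)[C@@](O)(CO[Si](C)(C)C(C)(C)C)CC/C=C(\C)CC/C=C(\C)C(OC)OC
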